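Labels: rings A, C and B are the catechin core. The ring D atoms are D1 (bridge CH2), D2 (OH), D3 (acetyl), D4 (OMe), D5 (CH3) and D6 (OH).
Enabling feature: in ring D the oxygen-bearing carbons D2, D4 and D6 alternate with the carbon-substituted D1, D3 and D5, and D3 carries an acyl group, so ring D is a folded tetraketide. Cutting D2–D3 unfolds it to the chain D2 (methyl ester)–D1–D6 (ketone)–D5–D4 (methyl enol ether)=D3–acetyl, with the D4 methoxyl already in place.
Retrosynthetic cuts, in order: five O–benzyl bonds; D2–D3 (ring D); D5–D4 (bis-silyl dienol ether plus acetylketene dimethyl acetal); bridge CH2–D1 (Knoevenagel condensation and reduction); C8–CHO (Br/Li exchange, DMF).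
Forward: rings A, B and C arrive intact with (+)-catechin. The chain is attached at C8 and lengthened by four carbons at D5. Ring D, the only ring made, is closed last before global hydrogenolysis.
Stereochemistry: C2 (R) and C3 (S) are those of (+)-catechin and are never touched. The D1 and D5 centres and the enol ether geometry are transient and vanish on aromatization.

Key step: step 10

Assumption: the D1 and D5 centres and the C=C geometries of 13, 15 and the D1=D6 bond of 16 arise as mixtures and are left undefined in the SMILES. The D4=D3 enol ether is drawn E (methoxyl trans to acetyl), the expected thermodynamic geometry. None of these elements survives step 10.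

Step 1
Reactants: 1 acetyl chloride; 2 1,1-dichloroethene
Product: 4 4,4-dichlorobut-3-en-2-one, via 4,4,4-trichlorobutan-2-one 3 (not isolated)
Conditions: AlCl3 (1.1 equiv), CH2Cl2, 0 °C to rt; ice/aq HCl; distillation (loss of HCl)
Reagents that add atoms: none
Why: Aliphatic Friedel–Crafts acylation: the acylium ion adds to the CH2 terminus of 2 because the resulting cation is stabilized by two chlorines, chloride capture gives 3, and loss of HCl is driven by conjugation with the ketone.

Step 2
Reactants: 4 4,4-dichlorobut-3-en-2-one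
Product: 5 4,4-dimethoxybut-3-en-2-one (acetylketene dimethyl acetal)
Conditions: NaOMe (2.1 equiv), MeOH, 0 °C to rt; filtration; distillation
Reagents that add atoms: sodium methoxide, C[O-].[Na+]
Why: Two consecutive vinylic addition–elimination substitutions at the β-carbon of the enone exchange both chlorides for methoxide and give a stable push–pull ketene acetal.

Step 3
Reactants: 6 (+)-catechin
Product: 7 (2R,3S)-5,7,3',4'-tetra-O-benzylcatechin
Conditions: BnBr (4.4 equiv), K2CO3 (5 equiv), DMF, 0 °C to rt, Ar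
Reagents that add atoms: benzyl bromide, BrCc1ccccc1
Why: Williamson ether synthesis in which carbonate deprotonates only the four phenols, so the C3 alcohol stays free and the mild, oxygen-free medium leaves C2 and C3 unchanged.

Step 4
Reactants: 7 (2R,3S)-5,7,3',4'-tetra-O-benzylcatechin
Product: 8 (2R,3S)-3,5,7,3',4'-penta-O-benzylcatechin
Conditions: NaH (1.5 equiv), BnBr (1.3 equiv), DMF, 0 °C to rt
Reagents that add atoms: benzyl bromide, BrCc1ccccc1
Why: Williamson ether synthesis of the secondary alkoxide; with every phenol capped, the strong base cannot open ring C through a quinone methide, so C2 is not epimerized.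

Step 5
Reactants: 8 (2R,3S)-3,5,7,3',4'-penta-O-benzylcatechin
Product: 9 (2R,3S)-8-bromo-3,5,7,3',4'-penta-O-benzylcatechin
Conditions: NBS (1.0 equiv), CH2Cl2, −78 °C to rt, dark
Reagents that add atoms: N-bromosuccinimide, O=C1CCC(=O)N1Br
Why: Electrophilic aromatic bromination, which on O-benzylated catechins goes to C8 of ring A rather than C6 when one equivalent of NBS is used at low temperature, while ring B is less activated.

Step 6
Reactants: 9 (2R,3S)-8-bromo-3,5,7,3',4'-penta-O-benzylcatechin
Product: 11 (2R,3S)-8-formyl-3,5,7,3',4'-penta-O-benzylcatechin, via 8-lithio-3,5,7,3',4'-penta-O-benzylcatechin 10 (not isolated)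
Conditions: n-BuLi (1.1 equiv), THF, −78 °C; DMF (3 equiv), −78 to 0 °C; H2O
Reagents that add atoms: N,N-dimethylformamide, CN(C)C=O
Why: Bromine–lithium exchange followed by formylation with DMF; at −78 °C the exchange outruns benzylic deprotonation, and aryllithium 10 is stabilized by its two ortho oxygens.

Step 7
Reactants: 11 (2R,3S)-8-formyl-3,5,7,3',4'-penta-O-benzylcatechin; 12 methyl 3-oxopentanoate
Product: 14 methyl 3-oxo-2-{[(2R,3S)-penta-O-benzylcatechin-8-yl]methyl}pentanoate, via Knoevenagel alkylidene keto ester 13 (not isolated)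
Conditions: 12 (1.5 equiv), piperidine (20 mol %), AcOH (20 mol %), toluene, Dean–Stark, reflux; then Hantzsch ester (diethyl 2,6-dimethyl-1,4-dihydropyridine-3,5-dicarboxylate, 1.3 equiv), 80 °C
Reagents that add atoms: none
Why: Knoevenagel condensation followed in the same flask by Hantzsch ester transfer hydrogenation of the doubly activated C=C, which spares ketone, ester and benzyl ethers; the new D1 centre forms without control and is erased in step 10.

Step 8
Reactants: 14 methyl 3-oxo-2-{[(2R,3S)-penta-O-benzylcatechin-8-yl]methyl}pentanoate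
Product: 15 1-methoxy-2-{[(2R,3S)-penta-O-benzylcatechin-8-yl]methyl}-1,3-bis(trimethylsilyloxy)penta-1,3-diene
Conditions: Me3SiOTf (2.3 equiv), Et3N (2.6 equiv), Et2O–toluene, 0 °C to rt; decant from the ammonium salt, concentrate, use crude
Reagents that add atoms: trimethylsilyl trifluoromethanesulfonate, C[Si](C)(C)OS(=O)(=O)C(F)(F)F
Why: Soft enolization and O-silylation of a β-keto ester, the one-step entry to 1,3-bis(silyloxy)-1,3-dienes (D5 holds the only enolizable protons left after the first silylation); the neutral diene is preferred to a lithium dianion, which the acetyl protons of 5 would quench or which would add to its carbonyl group.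

Step 9
Reactants: 15 1-methoxy-2-{[(2R,3S)-penta-O-benzylcatechin-8-yl]methyl}-1,3-bis(trimethylsilyloxy)penta-1,3-diene; 5 4,4-dimethoxybut-3-en-2-one
Product: 17 methyl (5E)-5-methoxy-4-methyl-3,7-dioxo-2-{[(2R,3S)-penta-O-benzylcatechin-8-yl]methyl}oct-5-enoate, via D1 trimethylsilyl enol ether 16 (not isolated)
Conditions: 5 (1.5 equiv), TiCl4 (1.1 equiv), 4 Å MS, CH2Cl2, −78 to −40 °C; sat. aq NaHCO3 at −40 °C, then rt
Reagents that add atoms: none
Why: Mukaiyama–Michael addition–elimination, the known first bond formation in the formal [3+3] cyclizations of 1,3-bis(silyloxy)dienes with 1,1-dimethoxyalk-1-en-3-ones: D5, the terminal and most nucleophilic carbon of 15, adds to the TiCl4-activated acetal carbon of 5 and methoxide leaves, while the D1 substituent and the cold basic quench hold back a second (aldol) bond; D5 forms without control and is erased in step 10.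

Step 10
Reactants: 17 methyl (5E)-5-methoxy-4-methyl-3,7-dioxo-2-{[(2R,3S)-penta-O-benzylcatechin-8-yl]methyl}oct-5-enoate
Product: 19 penta-O-benzylpilosanol N, via ring-closed cyclohexenedione tautomer 18 (not isolated)
Conditions: Mg(OMe)2 (4 equiv), MeOH–THF (1:1), 60 °C, Ar; cold 1 M HCl
Reagents that add atoms: none
Why: Proposed new method: Mg(OMe)2 reversibly removes the D5 proton, which is acidified by the D6 ketone on one side and by the D4=D3–acetyl vinylogous ester on the other, and the dienolate, with magnesium bridging the D6 oxygen and the D2 ester carbonyl, attacks D2 through its α-carbon D3; methoxide is expelled to give 18, whose enolization to the arene (held as its magnesium phenolate) makes the sequence irreversible. The closest known reaction type is the base- or Mg(OMe)2-mediated Claisen (Dieckmann-type) folding of 3,5,7-triketo esters to acylphloroglucinols; what has not been shown is this closure with the central carbonyl locked as a methyl enol ether. Ring D closes in a 6-(enolexo)-exo-trig acyl substitution that forms the D2–D3 bond. No stereocentre is created, the D1 and D5 centres and the enol ether geometry disappear (D4–D3 is a single bond in the dienolate), and C2 and C3 of the fully O-benzylated flavan cannot epimerize. The selectivity needed is C-acylation from D3 onto D2 over lactonization and aldol modes: pyrone formation is excluded because the D4 oxygen is methylated, attack of D1 on the acetyl carbonyl gives an aldolate with a quaternary D1 that cannot aromatize and reverts, and attack of the acetyl methyl on D6 needs a far less acidic proton and a carbonyl that is masked as enolate. Methoxide in methanol keeps ester exchange and addition–elimination at D4 degenerate and lets the unreactive D1 enolate equilibrate with the reactive D5 dienolate.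

Step 11
Reactants: 19 penta-O-benzylpilosanol N
Product: 20 pilosanol N
Conditions: H2 (1 atm), Pd(OH)2/C (20 wt %), THF–MeOH (1:1), rt; filtration under Ar
Reagents that add atoms: none
Why: Catalytic hydrogenolysis of benzyl ethers, the usual last step for benzylated flavan-3-ols; under neutral conditions at 1 atm the chelated aryl ketone, the diarylmethane bridge and the C2–O bond should persist and C2 and C3 are unaffected.

Compound list
1 | acetyl chloride | CC(=O)Cl | starting material
2 | 1,1-dichloroethene | C=C(Cl)Cl | starting material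
3 | 4,4,4-trichlorobutan-2-one | CC(=O)CC(Cl)(Cl)Cl | intermediate
4 | 4,4-dichlorobut-3-en-2-one | CC(=O)C=C(Cl)Cl | intermediate
5 | 4,4-dimethoxybut-3-en-2-one | CC(=O)C=C(OC)OC | intermediate
6 | (+)-catechin, (2R,3S) | O[C@H]1Cc2c(O)cc(O)cc2O[C@@H]1c1ccc(O)c(O)c1 | starting material
7 | (2R,3S)-5,7,3',4'-tetra-O-benzylcatechin | c1c(OCc2ccccc2)cc(OCc2ccccc2)c2c1O[C@H](c1ccc(OCc3ccccc3)c(OCc3ccccc3)c1)[C@@H](O)C2 | intermediate
8 | (2R,3S)-3,5,7,3',4'-penta-O-benzylcatechin | c1c(OCc2ccccc2)cc(OCc2ccccc2)c2c1O[C@H](c1ccc(OCc3ccccc3)c(OCc3ccccc3)c1)[C@@H](OCc1ccccc1)C2 | intermediate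
9 | (2R,3S)-8-bromo-3,5,7,3',4'-penta-O-benzylcatechin | Brc1c(OCc2ccccc2)cc(OCc2ccccc2)c2c1O[C@H](c1ccc(OCc3ccccc3)c(OCc3ccccc3)c1)[C@@H](OCc1ccccc1)C2 | intermediate
10 | (2R,3S)-8-lithio-3,5,7,3',4'-penta-O-benzylcatechin | [Li]c1c(OCc2ccccc2)cc(OCc2ccccc2)c2c1O[C@H](c1ccc(OCc3ccccc3)c(OCc3ccccc3)c1)[C@@H](OCc1ccccc1)C2 | intermediate
11 | (2R,3S)-8-formyl-3,5,7,3',4'-penta-O-benzylcatechin | O=Cc1c(OCc2ccccc2)cc(OCc2ccccc2)c2c1O[C@H](c1ccc(OCc3ccccc3)c(OCc3ccccc3)c1)[C@@H](OCc1ccccc1)C2 | intermediate
12 | methyl 3-oxopentanoate | CCC(=O)CC(=O)OC | starting material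
13 | methyl 3-oxo-2-{[(2R,3S)-penta-O-benzylcatechin-8-yl]methylidene}pentanoate (E/Z mixture) | CCC(=O)C(=Cc1c(OCc2ccccc2)cc(OCc2ccccc2)c2c1O[C@H](c1ccc(OCc3ccccc3)c(OCc3ccccc3)c1)[C@@H](OCc1ccccc1)C2)C(=O)OC | intermediate
14 | methyl 3-oxo-2-{[(2R,3S)-penta-O-benzylcatechin-8-yl]methyl}pentanoate (D1 epimers) | CCC(=O)C(Cc1c(OCc2ccccc2)cc(OCc2ccccc2)c2c1O[C@H](c1ccc(OCc3ccccc3)c(OCc3ccccc3)c1)[C@@H](OCc1ccccc1)C2)C(=O)OC | intermediate
15 | 1-methoxy-2-{[(2R,3S)-penta-O-benzylcatechin-8-yl]methyl}-1,3-bis(trimethylsilyloxy)penta-1,3-diene (geometric isomers) | CC=C(O[Si](C)(C)C)C(Cc1c(OCc2ccccc2)cc(OCc2ccccc2)c2c1O[C@H](c1ccc(OCc3ccccc3)c(OCc3ccccc3)c1)[C@@H](OCc1ccccc1)C2)=C(OC)O[Si](C)(C)C | intermediate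
16 | methyl (5E)-5-methoxy-4-methyl-7-oxo-2-{[(2R,3S)-penta-O-benzylcatechin-8-yl]methyl}-3-(trimethylsilyloxy)octa-2,5-dienoate | COC(=O)C(Cc1c(OCc2ccccc2)cc(OCc2ccccc2)c2c1O[C@H](c1ccc(OCc3ccccc3)c(OCc3ccccc3)c1)[C@@H](OCc1ccccc1)C2)=C(O[Si](C)(C)C)C(C)/C(OC)=C\C(C)=O | intermediate
17 | methyl (5E)-5-methoxy-4-methyl-3,7-dioxo-2-{[(2R,3S)-penta-O-benzylcatechin-8-yl]methyl}oct-5-enoate (D1/D5 epimers) | COC(=O)C(Cc1c(OCc2ccccc2)cc(OCc2ccccc2)c2c1O[C@H](c1ccc(OCc3ccccc3)c(OCc3ccccc3)c1)[C@@H](OCc1ccccc1)C2)C(=O)C(C)/C(OC)=C\C(C)=O | intermediate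
18 | 4-acetyl-5-methoxy-6-methyl-2-{[(2R,3S)-penta-O-benzylcatechin-8-yl]methyl}cyclohex-5-ene-1,3-dione | COC9=C(C)C(=O)C(Cc1c(OCc2ccccc2)cc(OCc2ccccc2)c2c1O[C@H](c1ccc(OCc3ccccc3)c(OCc3ccccc3)c1)[C@@H](OCc1ccccc1)C2)C(=O)C9C(C)=O | intermediate
19 | penta-O-benzylpilosanol N, 1-(2,4-dihydroxy-6-methoxy-5-methyl-3-{[(2R,3S)-penta-O-benzylcatechin-8-yl]methyl}phenyl)ethanone | COc9c(C)c(O)c(Cc1c(OCc2ccccc2)cc(OCc2ccccc2)c2c1O[C@H](c1ccc(OCc3ccccc3)c(OCc3ccccc3)c1)[C@@H](OCc1ccccc1)C2)c(O)c9C(C)=O | intermediate
20 | pilosanol N, (2R,3S) | COc1c(C)c(O)c(Cc2c(O)cc(O)c3c2O[C@H](c2ccc(O)c(O)c2)[C@@H](O)C3)c(O)c1C(C)=O | target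

Total step count: 11. Longest linear sequence: 9 steps (steps 3 to 11, from (+)-catechin).

Steps most likely to fail

Step 10 (ring closure).
- What may go wrong: D1, the most acidic site, may hold the substrate as an inert magnesium β-keto ester chelate. Attack on the ester would then be slower than retro-Claisen scission at D6 or aldol closure of the acetyl methyl onto D6.
- Fallback by known chemistry: ring D is brought in as a finished arene and only the bridge bond CH2–D1 is made.
- It sets out from 11, which NaBH4 (THF–MeOH, 0 °C) reduces to (2R,3S)-8-(hydroxymethyl)-3,5,7,3',4'-penta-O-benzylcatechin F1.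
- In parallel, purchased 2,4,6-trihydroxy-3-methylacetophenone is benzylated (BnBr, 2 equiv, K2CO3, acetone) at the non-chelated 4-hydroxyl and at the less hindered of the two chelating hydroxyls. This gives 1-[4,6-bis(benzyloxy)-2-hydroxy-3-methylphenyl]ethanone F2.
- The remaining hydroxyl between acetyl and methyl is methylated (Me2SO4, K2CO3, acetone, reflux) to 1-[4,6-bis(benzyloxy)-2-methoxy-3-methylphenyl]ethanone F3.
- Hydrogenolysis (H2, Pd/C, EtOAc) gives 1-(4,6-dihydroxy-2-methoxy-3-methylphenyl)ethanone F4.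
- Acid-catalysed Friedel–Crafts benzylation of excess F4 with F1 (Sc(OTf)3, 5 mol %, CH2Cl2–MeCN, 0 °C) at D1, its only free ring carbon, comes back to the route at 19.

Step 9 (D5–D4 bond).
- What may go wrong: addition to the acetyl carbonyl instead of the acetal carbon; a follow-up aldol closure of the D1 silyl enol ether onto the acetyl group; acid-induced cyclodehydration of the 1,5-dicarbonyl array towards a pyrylium or γ-pyrone; or Lewis-acid loss of benzyl ethers.
- Fallback: the chain extension is moved ahead of the conjugate reduction. D1 is then an sp2 carbon without nucleophilicity, and only one silyl enol ether is present.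
- It sets out from 13, now isolated after the condensation half of step 7.
- Me3SiOTf/Et3N (CH2Cl2, 0 °C) gives methyl 2-{[(2R,3S)-penta-O-benzylcatechin-8-yl]methylidene}-3-(trimethylsilyloxy)pent-3-enoate F5.
- Mukaiyama–Michael addition–elimination on 5 (TiCl4, CH2Cl2, −78 °C) gives methyl (5E)-5-methoxy-4-methyl-3,7-dioxo-2-{[(2R,3S)-penta-O-benzylcatechin-8-yl]methylidene}oct-5-enoate F6.
- Hantzsch ester (toluene, 80 °C) reduces only the doubly acceptor-activated arylidene C=C, not the donor-substituted D4=D3 bond, and the sequence comes back to the route at 17.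

Step 7 (bridge CH2–D1).
- What may go wrong: slow condensation of the hindered, electron-rich 2,6-dialkoxybenzaldehyde with a moderately acidic keto ester; Michael addition of a second keto ester; or incomplete hydride transfer.
- Fallback: the bridge is made with a far more acidic carbon acid and the propionyl group is added afterwards.
- It sets out from 11. Meldrum's acid, L-proline (cat.) and Hantzsch ester in EtOH at rt (three-component reductive alkylation) give 2,2-dimethyl-5-{[(2R,3S)-penta-O-benzylcatechin-8-yl]methyl}-1,3-dioxane-4,6-dione F7.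
- Reflux in MeOH–toluene opens it to 3-methoxy-3-oxo-2-{[(2R,3S)-penta-O-benzylcatechin-8-yl]methyl}propanoic acid F8.
- i-PrMgCl (2 equiv), then 1-propionylimidazole in THF (decarboxylative Claisen condensation of Masamune–Brooks type) comes back to the route at 14.

Further compounds
F1 | step 10 | (2R,3S)-8-(hydroxymethyl)-3,5,7,3',4'-penta-O-benzylcatechin | OCc1c(OCc2ccccc2)cc(OCc2ccccc2)c2c1O[C@H](c1ccc(OCc3ccccc3)c(OCc3ccccc3)c1)[C@@H](OCc1ccccc1)C2
F2 | step 10 | 1-[4,6-bis(benzyloxy)-2-hydroxy-3-methylphenyl]ethanone | CC(=O)c1c(O)c(C)c(OCc2ccccc2)cc1OCc1ccccc1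
F3 | step 10 | 1-[4,6-bis(benzyloxy)-2-methoxy-3-methylphenyl]ethanone | CC(=O)c1c(OC)c(C)c(OCc2ccccc2)cc1OCc1ccccc1
F4 | step 10 | 1-(4,6-dihydroxy-2-methoxy-3-methylphenyl)ethanone | CC(=O)c1c(OC)c(C)c(O)cc1O
F5 | step 9 | methyl 2-{[(2R,3S)-penta-O-benzylcatechin-8-yl]methylidene}-3-(trimethylsilyloxy)pent-3-enoate | CC=C(O[Si](C)(C)C)C(=Cc1c(OCc2ccccc2)cc(OCc2ccccc2)c2c1O[C@H](c1ccc(OCc3ccccc3)c(OCc3ccccc3)c1)[C@@H](OCc1ccccc1)C2)C(=O)OC
F6 | step 9 | methyl (5E)-5-methoxy-4-methyl-3,7-dioxo-2-{[(2R,3S)-penta-O-benzylcatechin-8-yl]methylidene}oct-5-enoate | COC(=O)C(=Cc1c(OCc2ccccc2)cc(OCc2ccccc2)c2c1O[C@H](c1ccc(OCc3ccccc3)c(OCc3ccccc3)c1)[C@@H](OCc1ccccc1)C2)C(=O)C(C)/C(OC)=C\C(C)=O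
F7 | step 7 | 2,2-dimethyl-5-{[(2R,3S)-penta-O-benzylcatechin-8-yl]methyl}-1,3-dioxane-4,6-dione | CC9(C)OC(=O)C(Cc1c(OCc2ccccc2)cc(OCc2ccccc2)c2c1O[C@H](c1ccc(OCc3ccccc3)c(OCc3ccccc3)c1)[C@@H](OCc1ccccc1)C2)C(=O)O9
F8 | step 7 | 3-methoxy-3-oxo-2-{[(2R,3S)-penta-O-benzylcatechin-8-yl]methyl}propanoic acid | COC(=O)C(Cc1c(OCc2ccccc2)cc(OCc2ccccc2)c2c1O[C@H](c1ccc(OCc3ccccc3)c(OCc3ccccc3)c1)[C@@H](OCc1ccccc1)C2)C(=O)O
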